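The ratio to find is free nucleophile lost per target made, and the rates in the midnight run point to a value for it.

| flask | electrophile | nucleophile | free base | remark | time |
|---|---|---|---|---|---|
| midnight | 20 mM | 1.1 equiv | 0.54 equiv | run made earlier |  |
| dusk | 20 mM | 1.1 equiv | 1.2 equiv | run made earlier |  |
| autumn | 40 mM | 1.1 equiv | 0.80 equiv | run made earlier |  |
| flask | 20 mM | 1.10 equiv | 0.800 equiv |  | 40 min |

| run | time / min | electrophile / % | target / % |
|---|---|---|---|
| midnight | 3.00 | 77.8 | 13.5 |
| midnight | 5.00 | 68.3 | 19.3 |
| midnight | 8.00 | 56.9 | 25.9 |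
| midnight | 12.0 | 47.1 | 31.8 |
| midnight | 15.0 | 41.2 | 35.0 |
| midnight | 25.0 | 31.5 | 41.0 |
| midnight | 40.0 | 25.1 | 45.8 |
| dusk | 6.00 | 64.4 | 21.7 |
| dusk | 12.0 | 47.1 | 31.3 |
| dusk | 15.0 | 41.5 | 34.6 |
| dusk | 25.0 | 30.7 | 40.9 |
| dusk | 30.0 | 28.4 | 43.1 |
| dusk | 40.0 | 25.7 | 46.0 |
| autumn | 8.00 | 47.7 | 36.8 |
| autumn | 15.0 | 33.5 | 44.8 |
| autumn | 25.0 | 26.3 | 49.4 |
| autumn | 30.0 | 24.8 | 50.6 |
| autumn | 40.0 | 22.9 | 52.6 |

(standard deviation of a reading: 0.3 percentage points)

- part of the electrophile that has reacted at 40 min
- share of the unused nucleophile that is free and not bound as protonated nucleophile, at 40 min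

- the analysis behind the earlier runs scatters by 0.3 percentage points, standard deviation
- on the list of suspects stand: 2 free base -> homo dimer; electrophile <-> dormant form; acid set free + free base <-> salt of the base; electrophile + nucleophile -> acid set free + target; nucleophile + acid set free <-> protonated nucleophile
- what has gone from electrophile into another species counts as reacted, even if it can come back
- the earlier runs do not show how much of nucleophile is bound; that part of a forecast is a guess

Read the midnight run row against row, in fractions of the charge. Over the first 3.00 min the target rises at 0.0450 min⁻¹; between 25.0 min and 40.0 min it rises at 0.00320 min⁻¹.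

Divide each rate by the mean electrophile and the mean free nucleophile in that interval. This gives an apparent second-order constant, in units of the charge. Counting one nucleophile lost per target, it goes from 0.0490 min⁻¹ to 0.0170 min⁻¹. Counting two, it goes from 0.0525 min⁻¹ to 0.0487 min⁻¹, which nearly holds.

So take each target to tie up a second nucleophile as protonated nucleophile. That is a guess, since no reading shows bound nucleophile.

At 40.0 min the midnight and dusk runs, with free base 0.54 equiv and 1.2 equiv, show target 45.8 % and 46.0 % and electrophile 25.1 % and 25.7 %, with scatter 0.3 percentage points. Your flask has base between these, so take their means: 74.6 % reacted and target 45.9 %.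

The free share, nucleophile charge minus twice the target, over charge minus the target once, is then 28.4 %.

The forecast gives 74.6 % and 28 %, on the same ground: “each acid released instead ties up one nucleophile”. The flask gives 74.7 % and 28.5 %.

    2 free base → homo dimer (k = 0.0600 L mol⁻¹ s⁻¹)
    electrophile ⇌ dormant form (K = 1.10, k = 5.50 × 10⁻⁴ s⁻¹)
    acid set free + free base ⇌ salt of the base (K = 140 L mol⁻¹, k = 0.420 L mol⁻¹ s⁻¹)
    electrophile + nucleophile → acid set free + target (k = 0.0440 L mol⁻¹ s⁻¹)
    nucleophile + acid set free ⇌ protonated nucleophile, settled at all times (K = 1.10 × 10⁵ L mol⁻¹)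

The flask's target at 40.0 min is 46.0 %, which puts the free share at 28.2 %. Now raise the electrophile to 34 mM, equivalents held. In that neighbour flask the target reaches 51.5 %, and the same reckoning gives a free share of 12.1 %. The neighbour flask itself gives 12.5 %, with 6.6 % of its charged nucleophile still unbound.

(The runs were computed with constants of no real substance, and the scatter is random.)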